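Ring B (ether oxygen at C1', hydroxyls at C2' and C4', carboxyl at C5', pentyl at C6') is read as the aromatised form of a malonate-derived cyclohexane-1,3-dione and disconnected at C5'–C6' and C3'–C4', so no aryl coupling is needed for the crowded O–C1' bond. In one operation the key step adds dibenzyl malonate to C6' of an α-aryloxy enone and closes ring B by Claisen condensation. The precursor is a non-3-en-2-one whose C3 carries the 8-oxygen of 6-benzyloxy-3-pentylisocoumarin (rings A and C complete), assembled by carbenoid O–H insertion and olefination. Benzyl groups on O6 and on the ring B carboxyl then fall in a single neutral hydrogenolysis.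

Key step: step 7

Numbering: isocoumarin locants (C1 to C8a) for rings A and C; ring B runs from the ether carbon C1' through C2' (OH), C3' (H), C4' (OH) and C5' (CO2H) to C6' (pentyl).
Assumption: the cyclohexane-1,3-diones are drawn as diketo tautomers although they should exist largely as enols, and the enone is drawn as its Z isomer although either alkene geometry converges in the key step.

Step 1
Reactants: 1 2,4-dimethoxy-6-methylbenzoic acid; 2 N-methoxy-N-methylhexanamide
Product: 4 2,4-dimethoxy-6-(2-oxoheptyl)benzoic acid, via dilithiated acid 3 (not isolated)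
Conditions: LiN(iPr)2 (2.2 equiv), THF, −78 to 0 °C; then 2, −78 °C to rt; aq. HCl
Reagents that add atoms: N-methoxy-N-methylhexanamide (2), CCCCCC(=O)N(C)OC
Why: Lateral lithiation and acylation of an o-toluate, in which the second equivalent of amide base deprotonates the methyl group next to the lithium carboxylate and the N-methoxy-N-methylamide acylates this carbanion only once because its chelated tetrahedral adduct survives until the acidic work-up.

Step 2
Reactants: 4 2,4-dimethoxy-6-(2-oxoheptyl)benzoic acid
Product: 5 6,8-dimethoxy-3-pentyl-1H-isochromen-1-one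
Conditions: Ac2O, 100 °C
Reagents that add atoms: none
Why: Enol lactonisation of a 2-(2-oxoalkyl)benzoic acid through its mixed anhydride, the enol oxygen of the benzylic ketone closing the six-membered lactone to give the conjugated isocoumarin without the strong base that would instead favour C-acylation to a naphthalenediol.

Step 3
Reactants: 5 6,8-dimethoxy-3-pentyl-1H-isochromen-1-one
Product: 6 6,8-dihydroxy-3-pentyl-1H-isochromen-1-one
Conditions: BBr3 (4 equiv), CH2Cl2, −78 °C to rt; then H2O
Reagents that add atoms: none
Why: Exhaustive Lewis acid demethylation of both aryl methyl ethers, a routine operation on 6,8-dimethoxyisocoumarins that leaves the lactone and the alkyl chain untouched.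

Step 4
Reactants: 6 6,8-dihydroxy-3-pentyl-1H-isochromen-1-one; 7 benzyl bromide
Product: 8 6-(benzyloxy)-8-hydroxy-3-pentyl-1H-isochromen-1-one
Conditions: BnBr (1.05 equiv), K2CO3, acetone, rt
Reagents that add atoms: benzyl bromide (7), BrCc1ccccc1
Why: Williamson etherification selective for O6, since the 6-hydroxyl (para to the carbon bearing C1=O) is the more acidic and unhindered one while the 8-hydroxyl is tied up in a hydrogen bond to the lactone carbonyl and should stay free with one equivalent of halide and a weak base.

Step 5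
Reactants: 8 6-(benzyloxy)-8-hydroxy-3-pentyl-1H-isochromen-1-one; 9 dimethyl (1-diazo-2-oxopropyl)phosphonate
Product: 10 dimethyl (1-{[6-(benzyloxy)-1-oxo-3-pentyl-1H-isochromen-8-yl]oxy}-2-oxopropyl)phosphonate (racemic)
Conditions: Rh2(OAc)4 (2 mol%), toluene, 80 °C, slow addition of 9 (1.5 equiv)
Reagents that add atoms: dimethyl (1-diazo-2-oxopropyl)phosphonate (9), CC(=O)C(=[N+]=[N-])P(=O)(OC)OC
Why: Rhodium carbenoid O–H insertion, in which the electrophilic acceptor/acceptor carbenoid is captured by the phenolic oxygen (oxonium ylide, then proton shift) under neutral conditions, so that no enolisable aryloxyacetone is ever exposed to base beside the lactone carbonyl; the new stereocentre forms as a racemate and disappears in step 6.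

Step 6
Reactants: 10 dimethyl (1-{[6-(benzyloxy)-1-oxo-3-pentyl-1H-isochromen-8-yl]oxy}-2-oxopropyl)phosphonate; 11 hexanal
Product: 12 (Z)-3-{[6-(benzyloxy)-1-oxo-3-pentyl-1H-isochromen-8-yl]oxy}non-3-en-2-one
Conditions: hexanal (1.5 equiv), LiCl, DBU, MeCN, 0 °C to rt
Reagents that add atoms: hexanal (11), CCCCCC=O
Why: Horner–Wadsworth–Emmons olefination under mild LiCl/amine conditions, in which the doubly stabilised phosphonate anion condenses with the aldehyde (far more electrophilic than the peri lactone carbonyl) and the phosphonate carbon becomes C3 of the enone, which fixes the aryloxy group on the α-carbon without the regiochemical ambiguity of an aldol condensation; the Z isomer (acetyl trans to pentyl) is expected to predominate.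

Step 7
Reactants: 12 (Z)-3-{[6-(benzyloxy)-1-oxo-3-pentyl-1H-isochromen-8-yl]oxy}non-3-en-2-one; 13 dibenzyl malonate
Product: 15 benzyl 3-{[6-(benzyloxy)-1-oxo-3-pentyl-1H-isochromen-8-yl]oxy}-4,6-dioxo-2-pentylcyclohexane-1-carboxylate (diastereomer mixture), via Michael adduct 14 (not isolated)
Conditions: NaH (1.05 equiv), dibenzyl malonate (1.2 equiv), THF, 0 °C to reflux; then cold 1 M HCl
Reagents that add atoms: dibenzyl malonate (13), O=C(CC(=O)OCc1ccccc1)OCc1ccccc1
Why: Proposed new method: sodium dibenzyl malonate should add in Michael fashion to C6', the pentyl-bearing β-carbon of the α-aryloxy enone (bond C5'–C6'), and after proton transfer the methyl ketone enolate of adduct 14 should attack one benzyl ester in a Claisen condensation (bond C3'–C4'), the expelled benzyloxide being consumed at once by the acidic 1,3-dione, so that the sequence is pulled forward and no free alkoxide remains to open the lactone of ring C. The closest known reaction type is the Michael–Claisen annulation of malonates with simple 3-alken-2-ones that gives 5-alkyl-4-carboalkoxycyclohexane-1,3-diones; an enone with an α-aryloxy group has not been shown in it, but the oxygen here sits on an electron-poor isocoumarin ring and should donate only weakly into the enone, so the β-carbon should remain electrophilic enough. Ring B closes by a 6-exo-trig attack of the enolate carbon on the ester carbonyl. No stereocontrol is sought: the three stereocentres created at C1, C2 and C3 of the cyclohexane (C1 epimerisable through the β-keto ester) give a diastereomer mixture that becomes one compound once step 8 flattens the ring. The selectivity required is that of enolate closure, and it is secured because, of the two α-carbons of the ketone, only the terminal CH3 can reach an ester carbonyl in a six-membered ring while C1' would have to form a cyclobutanone; attack of the C1' enolate on the neighbouring C1 lactone carbonyl should not drain material, because it would give a quaternary, non-enolisable β-diketone that forms reversibly, whereas the Claisen product is trapped as its enolate.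

Step 8
Reactants: 15 benzyl 3-{[6-(benzyloxy)-1-oxo-3-pentyl-1H-isochromen-8-yl]oxy}-4,6-dioxo-2-pentylcyclohexane-1-carboxylate
Product: 17 benzyl 3-{[6-(benzyloxy)-1-oxo-3-pentyl-1H-isochromen-8-yl]oxy}-4,6-dihydroxy-2-pentylbenzoate, via bromodione 16 (not isolated)
Conditions: Br2 (1.0 equiv), DMF, 0 °C; then 70 °C
Reagents that add atoms: none
Why: Dehydrogenation of a cyclohexane-1,3-dione to a resorcinol by bromination and dehydrobromination, in which one equivalent of bromine should be consumed at the enolised C5 between the two carbonyls and the bromodione should lose HBr on warming through its enol towards C3, so that C2–C3 becomes unsaturated and the ring tautomerises to the benzyl resorcylate with all three sp3 stereocentres erased.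

Step 9
Reactants: 17 benzyl 3-{[6-(benzyloxy)-1-oxo-3-pentyl-1H-isochromen-8-yl]oxy}-4,6-dihydroxy-2-pentylbenzoate
Product: 18 4,6-dihydroxy-3-[(6-hydroxy-1-oxo-3-pentyl-1H-isochromen-8-yl)oxy]-2-pentylbenzoic acid (CNP0439913.0)
Conditions: H2 (1 atm), 10% Pd/C, EtOAc, rt, stopped after two equivalents of H2
Reagents that add atoms: none
Why: Catalytic hydrogenolysis of the benzyl ether and the benzyl ester, which should be much faster than saturation of the trisubstituted C3=C4 enol lactone bond and frees the resorcylic acid under neutral conditions at room temperature, avoiding the decarboxylation that threatens such acids when a hindered alkyl ester has to be saponified.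

Compound list
1 | 2,4-dimethoxy-6-methylbenzoic acid | Cc1cc(OC)cc(OC)c1C(=O)O | starting material
2 | N-methoxy-N-methylhexanamide | CCCCCC(=O)N(C)OC | starting material
3 | lithium 2,4-dimethoxy-6-(lithiomethyl)benzoate | [Li]Cc1cc(OC)cc(OC)c1C(=O)O[Li] | intermediate
4 | 2,4-dimethoxy-6-(2-oxoheptyl)benzoic acid | CCCCCC(=O)Cc1cc(OC)cc(OC)c1C(=O)O | intermediate
5 | 6,8-dimethoxy-3-pentyl-1H-isochromen-1-one | CCCCCc1cc2cc(OC)cc(OC)c2c(=O)o1 | intermediate
6 | 6,8-dihydroxy-3-pentyl-1H-isochromen-1-one | CCCCCc1cc2cc(O)cc(O)c2c(=O)o1 | intermediate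
7 | benzyl bromide | BrCc1ccccc1 | starting material
8 | 6-(benzyloxy)-8-hydroxy-3-pentyl-1H-isochromen-1-one | CCCCCc1cc2cc(OCc3ccccc3)cc(O)c2c(=O)o1 | intermediate
9 | dimethyl (1-diazo-2-oxopropyl)phosphonate | CC(=O)C(=[N+]=[N-])P(=O)(OC)OC | starting material
10 | dimethyl (1-{[6-(benzyloxy)-1-oxo-3-pentyl-1H-isochromen-8-yl]oxy}-2-oxopropyl)phosphonate (racemic) | CCCCCc1cc2cc(OCc3ccccc3)cc(OC(C(C)=O)P(=O)(OC)OC)c2c(=O)o1 | intermediate
11 | hexanal | CCCCCC=O | starting material
12 | (Z)-3-{[6-(benzyloxy)-1-oxo-3-pentyl-1H-isochromen-8-yl]oxy}non-3-en-2-one | CCCCC/C=C(\Oc1cc(OCc2ccccc2)cc2cc(CCCCC)oc(=O)c12)C(C)=O | intermediate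
13 | dibenzyl malonate (dibenzyl propanedioate) | O=C(CC(=O)OCc1ccccc1)OCc1ccccc1 | starting material
14 | dibenzyl 2-(3-{[6-(benzyloxy)-1-oxo-3-pentyl-1H-isochromen-8-yl]oxy}-2-oxononan-4-yl)propanedioate (diastereomer mixture) | CCCCCC(C(Oc1cc(OCc2ccccc2)cc2cc(CCCCC)oc(=O)c12)C(C)=O)C(C(=O)OCc1ccccc1)C(=O)OCc1ccccc1 | intermediate
15 | benzyl 3-{[6-(benzyloxy)-1-oxo-3-pentyl-1H-isochromen-8-yl]oxy}-4,6-dioxo-2-pentylcyclohexane-1-carboxylate (diastereomer mixture) | O=C(OCc1ccccc1)C1C(=O)CC(=O)C(Oc2cc(OCc3ccccc3)cc3cc(CCCCC)oc(=O)c23)C1CCCCC | intermediate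
16 | benzyl 5-bromo-3-{[6-(benzyloxy)-1-oxo-3-pentyl-1H-isochromen-8-yl]oxy}-4,6-dioxo-2-pentylcyclohexane-1-carboxylate (diastereomer mixture) | O=C(OCc1ccccc1)C1C(=O)C(Br)C(=O)C(Oc2cc(OCc3ccccc3)cc3cc(CCCCC)oc(=O)c23)C1CCCCC | intermediate
17 | benzyl 3-{[6-(benzyloxy)-1-oxo-3-pentyl-1H-isochromen-8-yl]oxy}-4,6-dihydroxy-2-pentylbenzoate | CCCCCc1cc2cc(OCc3ccccc3)cc(Oc3c(O)cc(O)c(C(=O)OCc4ccccc4)c3CCCCC)c2c(=O)o1 | intermediate
18 | 4,6-dihydroxy-3-[(6-hydroxy-1-oxo-3-pentyl-1H-isochromen-8-yl)oxy]-2-pentylbenzoic acid | CCCCCc1cc2cc(O)cc(Oc3c(O)cc(O)c(C(=O)O)c3CCCCC)c2c(=O)o1 | target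

Total step count: 9. Longest linear sequence: 9 steps (1 to 18); all other components are purchased.

Steps most likely to fail

Step 7 (proposed new method). Conjugate addition may be too slow on a trisubstituted enone that carries an oxygen donor on its α-carbon. Under forcing conditions the C1' enolate or benzyloxide may attack the C1 lactone carbonyl and open ring C. The fallback uses known chemistry, an Ullmann diaryl ether synthesis, and accepts making the crowded O–C1' bond by coupling; it sets out from phenol 8 and returns to the route at target 18. Commercial olivetolic acid (2,4-dihydroxy-6-pentylbenzoic acid) would be perbenzylated (BnBr, K2CO3, DMF, 60 °C) to benzyl 2,4-bis(benzyloxy)-6-pentylbenzoate F1. Iodination at the position para to the 2-benzyloxy group and next to the pentyl chain (NIS, cat. CF3CO2H, MeCN) should give benzyl 4,6-bis(benzyloxy)-3-iodo-2-pentylbenzoate F2. Copper-catalysed coupling with 8 (CuI, picolinic acid, K3PO4, DMSO, 90 °C) should give benzyl 4,6-bis(benzyloxy)-3-{[6-(benzyloxy)-1-oxo-3-pentyl-1H-isochromen-8-yl]oxy}-2-pentylbenzoate F3, and hydrogenolysis under the conditions of step 9 should remove all four benzyl groups to give 18.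

Step 5. Capture of the carbenoid by the hydrogen-bonded, peri-hindered 8-hydroxyl may be slow, so that carbene dimerisation or attack at C3=C4 or at a benzyl ring competes. The fallback forms the C–O bond by substitution and the alkene by a directed aldol sequence; it sets out from 8 and returns at 12. Alkylation with chloroacetone (K2CO3, cat. KI, acetone, rt, kept mild because the aryloxyacetone enolate lies next to the lactone carbonyl) should give 1-{[6-(benzyloxy)-1-oxo-3-pentyl-1H-isochromen-8-yl]oxy}propan-2-one F4. Soft enolisation towards the more acidic aryloxy-bearing carbon (TMSOTf, Et3N, CH2Cl2, 0 °C) should give 6-(benzyloxy)-3-pentyl-8-{[(Z)-2-(trimethylsilyloxy)prop-1-en-1-yl]oxy}-1H-isochromen-1-one F5. Mukaiyama aldol addition to hexanal (cat. Sc(OTf)3, CH2Cl2, −78 °C; aq. HCl) should give 3-{[6-(benzyloxy)-1-oxo-3-pentyl-1H-isochromen-8-yl]oxy}-4-hydroxynonan-2-one F6. Mesylation (MsCl, Et3N, CH2Cl2, 0 °C) to 3-{[6-(benzyloxy)-1-oxo-3-pentyl-1H-isochromen-8-yl]oxy}-2-oxononan-4-yl methanesulfonate F7 and elimination with DBU should then give 12.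

Step 8. Bromine may be transferred from the bromodione to activated ring positions (C3' of the new resorcinol, C5 and C7 of ring A, C4 of ring C). The HBr released on warming may also cleave the benzyl ester, after which the free acid could decarboxylate. The fallback is a halogen-free dehydrogenation by hydride abstraction; it sets out from 15 and returns at 17 with no new compound on the way: DDQ (1.1 equiv) in 1,4-dioxane at 80 °C should oxidise the enol form of 15 directly to 17.

Further compounds
F1 | step 7 | benzyl 2,4-bis(benzyloxy)-6-pentylbenzoate | CCCCCc1cc(OCc2ccccc2)cc(OCc2ccccc2)c1C(=O)OCc1ccccc1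
F2 | step 7 | benzyl 4,6-bis(benzyloxy)-3-iodo-2-pentylbenzoate | CCCCCc1c(I)c(OCc2ccccc2)cc(OCc2ccccc2)c1C(=O)OCc1ccccc1
F3 | step 7 | benzyl 4,6-bis(benzyloxy)-3-{[6-(benzyloxy)-1-oxo-3-pentyl-1H-isochromen-8-yl]oxy}-2-pentylbenzoate | CCCCCc1cc2cc(OCc3ccccc3)cc(Oc3c(OCc4ccccc4)cc(OCc4ccccc4)c(C(=O)OCc4ccccc4)c3CCCCC)c2c(=O)o1
F4 | step 5 | 1-{[6-(benzyloxy)-1-oxo-3-pentyl-1H-isochromen-8-yl]oxy}propan-2-one | CCCCCc1cc2cc(OCc3ccccc3)cc(OCC(C)=O)c2c(=O)o1
F5 | step 5 | 6-(benzyloxy)-3-pentyl-8-{[(Z)-2-(trimethylsilyloxy)prop-1-en-1-yl]oxy}-1H-isochromen-1-one | C/C(O[Si](C)(C)C)=C/Oc1cc(OCc2ccccc2)cc2cc(CCCCC)oc(=O)c12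
F6 | step 5 | 3-{[6-(benzyloxy)-1-oxo-3-pentyl-1H-isochromen-8-yl]oxy}-4-hydroxynonan-2-one (diastereomer mixture) | CCCCCC(O)C(Oc1cc(OCc2ccccc2)cc2cc(CCCCC)oc(=O)c12)C(C)=O
F7 | step 5 | 3-{[6-(benzyloxy)-1-oxo-3-pentyl-1H-isochromen-8-yl]oxy}-2-oxononan-4-yl methanesulfonate (diastereomer mixture) | CCCCCC(OS(C)(=O)=O)C(Oc1cc(OCc2ccccc2)cc2cc(CCCCC)oc(=O)c12)C(C)=O
F0 | step 8 | none | none
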